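I decided to leave the rates aside and count balances, since the zeta run barely moved after its first reading at 1.33 h: J went from 43.2% to 44.5%.

all flasks: X 1.19 M

|  | D | E | remark | time |
|---|---|---|---|---|
| zeta | 2.4 M | 0.85 M | run made earlier |  |
| eta | 1.7 M | 1.7 M | run made earlier |  |
| flask | 1.7 M | 0.850 M |  | 5.0 h |

| run | time / h | J / % | Q / % |
|---|---|---|---|
| zeta | 1.33 | 43.2 | 26.4 |
| zeta | 2.50 | 44.0 | 26.9 |
| zeta | 4.00 | 43.6 | 27.2 |
| zeta | 5.00 | 44.5 | 26.7 |
| eta | 1.33 | 27.8 | 33.8 |
| eta | 2.50 | 27.7 | 31.0 |
| eta | 4.00 | 28.0 | 30.7 |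
| eta | 5.00 | 28.8 | 30.7 |

(each reading ± 0.5 percentage points)

- ratio of J to Q at 25 s
- ratio of J to Q at 5.0 h
- which of J and Q there is more of at 5.0 h

How much E reaches G? In zeta, cD at 2.4 M stood above cE and cX together, 2.04 M, so I took X and E as the limiting reagents and X as wholly used, each X ending in J or L. Mean J there was 1.05 M, which left 0.138 M for L. Q and L each carry one E, so with mean Q at 0.643 M, delivered E came to 0.781 M, a share of 91.9%. I put the rest down to Z and assumed the same share for the flask.

Does the flask leave X over? I named spare X the charge cX plus delivered E minus the charge cD: 0.271 M. It stood above zero, cX plus delivered E being more than cD, so I reckoned that this X turned Q into L. That gave J as 0.919 M and Q as 0.510 M, a ratio of 1.80 with J ahead. The early time 25 s lies before any reading, and a balance cannot reach it, so I left that ratio open.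

The forecast gave 1.5 at 25 s, 1.75 at 5.0 h and J ahead, holding that “capacity slightly exceeds D”.

The flask gave 0.0478 at 25 s and 1.87 at 5.0 h, with J at 54.3% and Q at 29.0%.

    D → G (k = 0.304 min⁻¹)
    2 E → Z (k = 0.0947 M⁻¹ min⁻¹)
    X + G → J (k = 0.466 M⁻¹ min⁻¹)
    E + G → Q (k = 15.7 M⁻¹ min⁻¹)
    X + Q → L (k = 0.0331 M⁻¹ min⁻¹)

Spare X was 16.0% of the charged D, and the flask's L stood at 15.7% at 5.00 h. For the neighbouring flask with cE at 0.34 M, other charges as in the recipe, the same share gave spare X as −0.197 M, below zero, cX plus delivered E being less than cD. So I reckoned X used up, and G left over at about 11.6% of the charged D plus whatever L formed. That neighbouring flask ended with X at 0% of its charge, L at 4.01% and G at 14.6%.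

The readings are calculated for an exercise; the scatter is artificial.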